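Ring B is numbered throughout as C1 (ketone carbon attached), C2 (OH), C3 (H), C4 (CH3), C5 (OCH3), C6 (CH2OAc). Compounds 1–9 are numbered as in the steps below.

## Analysis of the target

Preacredinone A (9) is an achiral diaryl ketone in which ring A is a 2,6-dimethoxyphenyl group and ring B is a benzene ring with five different substituents in a fixed order; there is no stereocentre. The only spatial feature is that the carbonyl has four ortho substituents, so ring A stands roughly perpendicular to it while the C2 hydroxyl holds it in the plane of ring B by a hydrogen bond. The benzylic acetate is the most sensitive group: it is cleaved by nucleophilic base, and it can be lost by 1,4-elimination whenever the neighbouring C5 oxygen is a free phenoxide. Hydroquinone-stage intermediates are prone to air oxidation under base, and an ortho-methoxyaryl ynone can cyclise through a methoxy oxygen if the alkyne is activated by a Lewis acid. Three things make the synthesis hard: the tetra-ortho-substituted ketone is difficult to make by joining two finished rings, the five substituents of ring B must be placed in order, and the two para oxygens must end up different, free at C2 and methylated at C5. The strategy rests on one feature of ring B: C2 to C5 carry O, H, CH3, O, which is the pattern of a 4-methyl-2-oxyfuran, with the ring oxygen becoming the C5 oxygen and the exocyclic oxygen the C2 oxygen. The adjacent carbons C1 and C6 carry an acyl group and an oxymethyl group, which is the pattern of an aryl ynone.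

## Retrosynthetic reasoning

**9 to 8 (O–CH3 bond at C5).** The C5 oxygen is the former furan oxygen, so the ring-forming step can only deliver it as a free phenol, and its methylation is therefore the last step. In diol 8, [2-(2,6-dimethoxybenzoyl)-3,6-dihydroxy-5-methylphenyl]methyl acetate, the two hydroxyls are already differentiated: the C2 hydroxyl is hydrogen-bonded to the ketone and the C5 hydroxyl is not. The forward step must methylate C5 only. It must also avoid a long-lived C5 phenoxide, because that phenoxide is ortho to the acetoxymethyl group and could expel the acetoxy group. A base-free methylation with a diazoalkane meets both demands, so alkylation under carbonate base is not used here.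

**8 to 2 and 5 (C5–C6 and C1–C2, through 7 and 6).** Ring B is opened across C5–C6 and C1–C2. This is a retro-(4+2) cut that leads, through the monosilyl hydroquinone 7 and the oxygen-bridged adduct 6, to the silyloxyfuran 2 and the ynone 5. The bond between C1 and the carbonyl carbon is deliberately not cut, because joining two complete, doubly ortho-substituted rings at a carbonyl is unreliable. In 5 the carbonyl is already attached to ring A and ring B is grown onto it. The gain is that the ring and all five substituents arise in one operation from two small pieces, with both oxygens in place. The forward reaction must give a single orientation, with the free α-carbon of 2 bonding to the β-carbon of 5. It must also not stop after that first bond.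

**5 to 3 and 4 (C(=O)–C(sp) bond).** The ynone is cut between the carbonyl and the alkyne, giving 2,6-dimethoxybenzoyl chloride 3 and propargyl acetate 4, both commercial. An acyl Sonogashira coupling makes this bond in one step and carries the acetate through unchanged, so no protecting-group exchange is needed at the benzylic oxygen.

**2 to 1 (O–Si bond).** The silyloxyfuran is the silyl dienol ether of the commercial butenolide 1. Soft enolisation with a silyl triflate and a tertiary amine gives it in one step. The methyl group at C4 of 1 is what becomes the C4 methyl of ring B.

## Alternatives that were turned down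

**Alternative 1:** Aryne insertion into a benzoic acid.
- Disconnection: C1–C(=O) and C2–O of ring B. Ring B becomes the C1–C2 aryne, drawn from the ortho-silylaryl triflate A1, and ring A with the carbonyl becomes 2,6-dimethoxybenzoic acid (A2).
- Forward key step: a fluoride source unmasks the aryne. The carboxylate of A2 adds through oxygen at C2, and the aryl anion at C1 takes the acyl group from that same oxygen. The net result is insertion into the acyl–oxygen bond, giving the ortho-hydroxy ketone A3.
- For it: it is metal-free and makes the hindered ketone and the free C2 hydroxyl together. C5 is a methyl ether from the start, so there is no late differentiation of two phenols. On that point it is stronger than the chosen route.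
- Against it: the aryne is flanked by H at C3 and an alkoxymethyl group at C6, which polarises it only weakly, so oxygen attack at C1 would compete. The acyl shift must place a 2,6-disubstituted aroyl group on a carbanion hindered on both sides, in competition with protonation to the aryl ester. A1 is itself a pentasubstituted benzene needing an estimated six to eight steps, so the ordering of five substituents is moved into the precursor rather than solved. Acetal removal and acetylation add two more steps after A3.
- Comparison: the chosen route builds the substitution pattern in the ring-forming step and should reach 9 in four steps. It gives up early differentiation of the oxygens and recovers it through chelation of the C2 hydroxyl.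

**Alternative 2:** Ring A grown from an acetyl group.
- Disconnection: ring A is cut at C1'–C2' and C1'–C6'. This leaves a complete ring B carrying an acetyl group (methyl ketone A4) and dimethyl glutarate (A5).
- Forward key step: the enolate of A4 is acylated by one ester of A5 (Claisen). The resulting β-diketone closes onto the second ester (Dieckmann-type) to give the 2-aroylcyclohexane-1,3-dione A6.
- For it: the hindered diaryl ketone never has to be made by joining two rings. The chemistry is ordinary carbonyl condensation with no regiochemical question. As a key step it is at least as predictable as the chosen cycloaddition.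
- Against it: it constructs the ring that can be bought (as in 3) and leaves the hard ring unsolved, since A4 is as heavily substituted as 9. After A6 the route still needs dehydrogenation of a chelated, enolised trione to a resorcinol, double methylation of two hydrogen-bonded phenols, removal of two acetals and a selective acetylation. That is well over ten steps in all.
- Comparison: the chosen strategy buys ring A and spends its one demanding step on ring B, where the difficulty lies.

**Alternative 3:** Gold-catalysed furan–yne phenol synthesis.
- Disconnection: C1–C6 and C2–C3 of ring B, with the C2 oxygen traced to a furan oxygen. The precursor is the furfuryl propargyl ether A7.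
- Forward key step: gold trichloride A9 (AuCl3, trivalent gold) activates the alkyne and the furan attacks it. The skeleton reorganises through carbenoid and arene-oxide stages to the phenol A8, closing ring B and a five-membered cyclic ether.
- For it: it is intramolecular, catalytic and atom-economical. The tether fixes the position of the phenol, which is firmer regiocontrol than the polarity control of the chosen route, and the C5 methoxy group is present from the start.
- Against it: A7 joins an acid-sensitive 3-methoxyfuran to a propargylic ether that is also benzylic to a 2,6-dimethoxyphenyl ring, a C–O bond that the Lewis-acidic A9 can ionise. A8 has the future carbonyl carbon as an ether CH, a stereocentre made only to be destroyed. Converting it needs selective oxidation of a hindered diaryl methine in the presence of the other benzylic CH2–O and a free phenol, then ring opening and acetylation.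
- Comparison: the chosen route delivers the ketone and the acetoxymethyl group at their final oxidation levels and needs far fewer steps.

Key step: step 3

Assumption: the silyl group of 7 is taken to stay on the C2 oxygen, the one it came in on; if it moved to the C5 oxygen, the HF work-up would still end at 8.

## Route

Step 1
Reactants: 1 4-methylfuran-2(5H)-one
Product: 2 tert-butyldimethyl[(4-methylfuran-2-yl)oxy]silane
Conditions: TBSOTf (1.1 equiv), Et3N (1.3 equiv), CH2Cl2, 0 °C
Reagents that add atoms: tert-butyldimethylsilyl trifluoromethanesulfonate, CC(C)(C)[Si](C)(C)OS(=O)(=O)C(F)(F)F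
Why: Soft enolisation of a butenolide, the standard preparation of 2-silyloxyfurans: the silyl triflate silylates the lactone carbonyl oxygen and Et3N removes a ring CH2 proton, preferred over the C4 methyl because only this gives the aromatic furan. 2 is hydrolytically labile, so it is freed from ammonium salts by pentane extraction and short-path distillation and used promptly.

Step 2
Reactants: 3 2,6-dimethoxybenzoyl chloride; 4 prop-2-yn-1-yl acetate
Product: 5 4-(2,6-dimethoxyphenyl)-4-oxobut-2-yn-1-yl acetate
Conditions: PdCl2(PPh3)2 (2 mol %), CuI (4 mol %), Et3N (1.2 equiv), THF, rt
Reagents that add atoms: none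
Why: Acyl Sonogashira coupling: the aroyl chloride adds oxidatively to zerovalent palladium (formed in the flask from the divalent precatalyst PdCl2(PPh3)2), the copper acetylide of 4 transmetalates, and reductive elimination forms the C(=O)–C(sp) bond. Room temperature and a near-stoichiometric amount of Et3N keep the acyl palladium from losing CO and protect the propargylic acetate and the product ynone from ionisation or amine addition.

Step 3
Reactants: 2 tert-butyldimethyl[(4-methylfuran-2-yl)oxy]silane; 5 4-(2,6-dimethoxyphenyl)-4-oxobut-2-yn-1-yl acetate
Product: 8 [2-(2,6-dimethoxybenzoyl)-3,6-dihydroxy-5-methylphenyl]methyl acetate, via oxanorbornadiene cycloadduct 6 (not isolated), via hydroquinone monosilyl ether 7 (not isolated)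
Conditions: 2 (1.5 equiv), PhMe (1 M), argon, rt → 80 °C; then HF·pyridine, THF, 0 °C
Reagents that add atoms: none
Why: This is the (4+2) cycloaddition of a 2-silyloxyfuran with an acetylenic ketone followed by aromatising opening of the oxygen bridge, a known route from 2-oxyfurans and activated alkynes to hydroquinone derivatives, applied here to a more hindered ynone. The electron-rich diene 2 and the electron-poor dienophile 5 combine with strongly unequal bond formation: the unsubstituted α-carbon of 2 (future C5, largest HOMO coefficient) bonds to the ynone carbon β to the carbonyl (future C6, bearing CH2OAc), and the carbonyl-bearing carbon (future C1) then closes onto the silyloxy carbon (future C2). Ring B is therefore closed by the intermolecular cycloaddition itself, both new bonds forming on one face of the planar furan, first as the 7-oxabicyclo[2.2.1]heptadiene 6. In 6 the bridgehead C2 is a mixed silyl ketal carbon, so its bond to the bridging oxygen ionises with help from the silyloxy lone pair, and loss of the C5 proton gives the aromatic monosilyl ether 7 with the furan oxygen on C5 and the former lactone carbonyl oxygen on C2. The two bridgehead stereocentres of racemic 6 are tied to each other by the bridge and vanish on aromatisation, so no stereocontrol is required. The selectivity needed is regiochemical and is secured by matched polarity: the most nucleophilic carbon of 2 meets the most electrophilic carbon of 5, while the 2,6-dimethoxyphenyl ring, twisted out of conjugation, neither deactivates the ynone nor shields C6. No Lewis acid is added, so that the reaction is not diverted to an open-chain Mukaiyama–Michael adduct and a methoxy oxygen is not drawn onto the activated alkyne. HF·pyridine then removes the aryl silyl group under acidic conditions, in which the C5 hydroxyl is never a phenoxide next to the acetoxymethyl group.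

Step 4
Reactants: 8 [2-(2,6-dimethoxybenzoyl)-3,6-dihydroxy-5-methylphenyl]methyl acetate
Product: 9 preacredinone A ([2-(2,6-dimethoxybenzoyl)-3-hydroxy-6-methoxy-5-methylphenyl]methyl acetate)
Conditions: CH2N2 (excess, in portions), Et2O–MeOH (9:1), 0 °C → rt
Reagents that add atoms: diazomethane, C=[N+]=[N-]
Why: O-Methylation of a phenol with diazomethane: the phenol protonates the reagent and the methyldiazonium phenoxide pair collapses at once to the aryl methyl ether and N2. The C2 hydroxyl, held in a hydrogen bond to the ketone, does not give up its proton at a useful rate (the classical way of sparing chelated hydroxyls), so only the C5 hydroxyl should react. Base-free conditions are chosen on purpose, because a free C5 phenoxide lies ortho to the acetoxymethyl group and could expel acetate.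

## Compound list

1 | 4-methylfuran-2(5H)-one | CC1=CC(=O)OC1 | starting material
2 | tert-butyldimethyl[(4-methylfuran-2-yl)oxy]silane | Cc1coc(O[Si](C)(C)C(C)(C)C)c1 | intermediate
3 | 2,6-dimethoxybenzoyl chloride | COc1cccc(OC)c1C(=O)Cl | starting material
4 | prop-2-yn-1-yl acetate | CC(=O)OCC#C | starting material
5 | 4-(2,6-dimethoxyphenyl)-4-oxobut-2-yn-1-yl acetate | CC(=O)OCC#CC(=O)c1c(OC)cccc1OC | intermediate
6 | {1-[(tert-butyldimethylsilyl)oxy]-2-(2,6-dimethoxybenzoyl)-5-methyl-7-oxabicyclo[2.2.1]hepta-2,5-dien-3-yl}methyl acetate (racemic, one enantiomer drawn; bridgehead C1 bears the silyloxy group, bridgehead C4 is CH; not isolated) | CC1=C[C@@]2(O[Si](C)(C)C(C)(C)C)O[C@@H]1C(COC(C)=O)=C2C(=O)c1c(OC)cccc1OC | intermediate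
7 | [3-{[tert-butyl(dimethyl)silyl]oxy}-2-(2,6-dimethoxybenzoyl)-6-hydroxy-5-methylphenyl]methyl acetate (not isolated) | CC(=O)OCc1c(O)c(C)cc(O[Si](C)(C)C(C)(C)C)c1C(=O)c1c(OC)cccc1OC | intermediate
8 | [2-(2,6-dimethoxybenzoyl)-3,6-dihydroxy-5-methylphenyl]methyl acetate | CC(=O)OCc1c(O)c(C)cc(O)c1C(=O)c1c(OC)cccc1OC | intermediate
9 | preacredinone A, [2-(2,6-dimethoxybenzoyl)-3-hydroxy-6-methoxy-5-methylphenyl]methyl acetate | COc1cccc(OC)c1C(=O)c1c(O)cc(C)c(OC)c1COC(C)=O | target

## Step count and least certain steps

Total: 4 steps. Longest linear sequence: 3 steps (1 → 2 → 8 → 9, or 3 → 5 → 8 → 9).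

**Step 3 (key step).**
- Risk: the cycloaddition may stall after the first bond. C5–C6 forms, but closure between the silyloxy carbon and the carbon carrying the bulky aroyl group fails, and silyl transfer then fixes an open-chain conjugate adduct. The reaction may also be slow, because the ynone is internal and the nucleophilic furan carbon is flanked by the C4 methyl. The heating then needed invites thermal loss of acetic acid from the ortho-hydroxybenzyl acetate and decomposition of the furan.
- Fallback: take the hindered aryl group out of the cycloaddition. The route is left at 2, which is combined with the smaller, more electrophilic ynal 4-{[tri(propan-2-yl)silyl]oxy}but-2-ynal F1, made by formylation of the commercial triisopropylsilyl ether of propargyl alcohol (n-BuLi, then DMF). The same cycloaddition and ring opening should give 6-{[tert-butyl(dimethyl)silyl]oxy}-3-hydroxy-4-methyl-2-({[tri(propan-2-yl)silyl]oxy}methyl)benzaldehyde F2. KHF2 in MeOH should then release only the aryl silyl ether, giving 3,6-dihydroxy-4-methyl-2-({[tri(propan-2-yl)silyl]oxy}methyl)benzaldehyde F3. The benzylic oxygen is now a silyl ether and not a leaving group, so MeI and K2CO3 in acetone can methylate the non-chelated hydroxyl to give 6-hydroxy-3-methoxy-4-methyl-2-({[tri(propan-2-yl)silyl]oxy}methyl)benzaldehyde F4. (2,6-Dimethoxyphenyl)lithium F5 is made from 1,3-dimethoxybenzene and n-BuLi and used in two equivalents, since the phenol is deprotonated first. It adds to the aldehyde to give the racemic carbinol 2-[(2,6-dimethoxyphenyl)(hydroxy)methyl]-4-methoxy-5-methyl-3-({[tri(propan-2-yl)silyl]oxy}methyl)phenol F6. MnO2 in CH2Cl2 oxidises this to (2,6-dimethoxyphenyl)[6-hydroxy-3-methoxy-4-methyl-2-({[tri(propan-2-yl)silyl]oxy}methyl)phenyl]methanone F7. TBAF gives (2,6-dimethoxyphenyl)[6-hydroxy-2-(hydroxymethyl)-3-methoxy-4-methylphenyl]methanone F8. Ac2O and pyridine at 0 °C acetylate the primary hydroxyl in preference to the chelated phenol, and the fallback rejoins the route at 9.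

**Step 4.**
- Risk: incomplete methylation, because the C5 hydroxyl is flanked by CH3 and CH2OAc and is only moderately acidic. If the reaction is forced, methylation may begin at the chelated C2 hydroxyl. A switch to carbonate-mediated alkylation would invite loss of acetate through the phenoxide.
- Fallback: replace selection by chelation with selection by protection. Step 3 is stopped before the HF treatment and the monosilyl ether 7 is isolated. Its only free hydroxyl, at C5, is methylated under Mitsunobu conditions (MeOH, PPh3, DIAD, THF) to give [3-{[tert-butyl(dimethyl)silyl]oxy}-2-(2,6-dimethoxybenzoyl)-6-methoxy-5-methylphenyl]methyl acetate F9. HF·pyridine then frees the C2 hydroxyl, and the fallback rejoins the route at 9. This depends on the assumption stated above about where the silyl group sits in 7.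

**Step 2.**
- Risk: ionisation of the propargylic C–O bond of 4 or 5 by zerovalent palladium, amine-induced decomposition of the γ-acetoxy ynone, and alkyne homocoupling if transmetalation at the doubly ortho-substituted acyl palladium is slow.
- Fallback: make the carbonyl–alkyne bond by acetylide addition instead of palladium catalysis. The route is left at 3, which is converted with N,O-dimethylhydroxylamine hydrochloride and Et3N into N,2,6-trimethoxy-N-methylbenzamide F10. {3-[(tert-Butyldimethylsilyl)oxy]prop-1-yn-1-yl}lithium F11, from the commercial silyl ether of propargyl alcohol and n-BuLi at −78 °C, adds to give 4-{[tert-butyl(dimethyl)silyl]oxy}-1-(2,6-dimethoxyphenyl)but-2-yn-1-one F12. HF·pyridine gives 1-(2,6-dimethoxyphenyl)-4-hydroxybut-2-yn-1-one F13, and Ac2O with pyridine acetylates it, rejoining the route at 5.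

## Further compounds

F1 | step 3 | 4-{[tri(propan-2-yl)silyl]oxy}but-2-ynal | O=CC#CCO[Si](C(C)C)(C(C)C)C(C)C
F2 | step 3 | 6-{[tert-butyl(dimethyl)silyl]oxy}-3-hydroxy-4-methyl-2-({[tri(propan-2-yl)silyl]oxy}methyl)benzaldehyde | O=Cc1c(O[Si](C)(C)C(C)(C)C)cc(C)c(O)c1CO[Si](C(C)C)(C(C)C)C(C)C
F3 | step 3 | 3,6-dihydroxy-4-methyl-2-({[tri(propan-2-yl)silyl]oxy}methyl)benzaldehyde | O=Cc1c(O)cc(C)c(O)c1CO[Si](C(C)C)(C(C)C)C(C)C
F4 | step 3 | 6-hydroxy-3-methoxy-4-methyl-2-({[tri(propan-2-yl)silyl]oxy}methyl)benzaldehyde | O=Cc1c(O)cc(C)c(OC)c1CO[Si](C(C)C)(C(C)C)C(C)C
F5 | step 3 | (2,6-dimethoxyphenyl)lithium | [Li]c1c(OC)cccc1OC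
F6 | step 3 | 2-[(2,6-dimethoxyphenyl)(hydroxy)methyl]-4-methoxy-5-methyl-3-({[tri(propan-2-yl)silyl]oxy}methyl)phenol (racemic) | COc1cccc(OC)c1C(O)c1c(O)cc(C)c(OC)c1CO[Si](C(C)C)(C(C)C)C(C)C
F7 | step 3 | (2,6-dimethoxyphenyl)[6-hydroxy-3-methoxy-4-methyl-2-({[tri(propan-2-yl)silyl]oxy}methyl)phenyl]methanone | COc1cccc(OC)c1C(=O)c1c(O)cc(C)c(OC)c1CO[Si](C(C)C)(C(C)C)C(C)C
F8 | step 3 | (2,6-dimethoxyphenyl)[6-hydroxy-2-(hydroxymethyl)-3-methoxy-4-methylphenyl]methanone | COc1cccc(OC)c1C(=O)c1c(O)cc(C)c(OC)c1CO
F9 | step 4 | [3-{[tert-butyl(dimethyl)silyl]oxy}-2-(2,6-dimethoxybenzoyl)-6-methoxy-5-methylphenyl]methyl acetate | CC(=O)OCc1c(OC)c(C)cc(O[Si](C)(C)C(C)(C)C)c1C(=O)c1c(OC)cccc1OC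
F10 | step 2 | N,2,6-trimethoxy-N-methylbenzamide | COc1cccc(OC)c1C(=O)N(C)OC
F11 | step 2 | {3-[(tert-butyldimethylsilyl)oxy]prop-1-yn-1-yl}lithium | [Li]C#CCO[Si](C)(C)C(C)(C)C
F12 | step 2 | 4-{[tert-butyl(dimethyl)silyl]oxy}-1-(2,6-dimethoxyphenyl)but-2-yn-1-one | COc1cccc(OC)c1C(=O)C#CCO[Si](C)(C)C(C)(C)C
F13 | step 2 | 1-(2,6-dimethoxyphenyl)-4-hydroxybut-2-yn-1-one | COc1cccc(OC)c1C(=O)C#CCO
A1 | alternative 1 | 4-methoxy-3-[(methoxymethoxy)methyl]-5-methyl-2-(trimethylsilyl)phenyl trifluoromethanesulfonate | COCOCc1c(OC)c(C)cc(OS(=O)(=O)C(F)(F)F)c1[Si](C)(C)C
A2 | alternative 1 | 2,6-dimethoxybenzoic acid | COc1cccc(OC)c1C(=O)O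
A3 | alternative 1 | (2,6-dimethoxyphenyl){6-hydroxy-3-methoxy-2-[(methoxymethoxy)methyl]-4-methylphenyl}methanone | COCOCc1c(OC)c(C)cc(O)c1C(=O)c1c(OC)cccc1OC
A4 | alternative 2 | 1-{3-methoxy-6-(methoxymethoxy)-2-[(methoxymethoxy)methyl]-4-methylphenyl}ethan-1-one | CC(=O)c1c(OCOC)cc(C)c(OC)c1COCOC
A5 | alternative 2 | dimethyl pentanedioate (dimethyl glutarate) | COC(=O)CCCC(=O)OC
A6 | alternative 2 | 2-{3-methoxy-6-(methoxymethoxy)-2-[(methoxymethoxy)methyl]-4-methylbenzoyl}cyclohexane-1,3-dione | O=C1CCCC(=O)C1C(=O)c1c(OCOC)cc(C)c(OC)c1COCOC
A7 | alternative 3 | 2-({[1-(2,6-dimethoxyphenyl)prop-2-yn-1-yl]oxy}methyl)-3-methoxy-4-methylfuran (racemic) | C#CC(OCc1occ(C)c1OC)c1c(OC)cccc1OC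
A8 | alternative 3 | 3-(2,6-dimethoxyphenyl)-7-methoxy-6-methyl-1,3-dihydro-2-benzofuran-4-ol (racemic) | COc1cccc(OC)c1C1OCc2c(OC)c(C)cc(O)c21
A9 | alternative 3 | gold trichloride | Cl[Au](Cl)Cl
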